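**Retrosynthetic overview**

1. The strategy rests on ring A of the flavone: C5, C6 and C7 each carry oxygen (the sulfate sits on the C7 oxygen) and C8 carries hydrogen, so C5–C6–C7–C8 is a 1,2,3-trioxygenated four-carbon diene unit fused onto the C4a=C8a bond of the 2-arylpyran-4-one (ring C).
2. Last disconnections: the three benzyl ethers (hydrogenolysis) and the O–S bond at C7 (SO3·pyridine on the only unchelated phenol of a 6-O-benzyl-5,7-dihydroxyflavone).
3. Key disconnection: C4a–C5 and C8–C8a, by Diels–Alder addition of a 2-benzyloxy-1-methoxy-1,3-bis(silyloxy)butadiene to the sulfinyl-bearing C=C of a 2-aryl-5-(p-tolylsulfinyl)pyran-4-one, followed by loss of sulfenic acid and methanol.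
4. The pyranone is made from methyl p-tolyl sulfoxide (acetylation, amide-acetal condensation) and 3,4-bis(benzyloxy)benzoyl chloride (enolate aroylation, acid ring closure); the diene from methyl acetoacetate (diazo transfer, O–H insertion with benzyl alcohol, double silylation).
5. Ring order: ring B is bought as the benzoic acid, ring C is closed in step 4, ring A is built last in step 9.

Key step: step 9

Assumption: the two sulfate monoesters of the route are drawn as free hydrogen sulfates, as in the target formula; the benzylated one would be handled as its pyridine-free sodium salt and the final one set free by cold H+ ion exchange. All sulfoxides are racemic at sulfur; the target has no stereocentre.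

**Step 1**
Reactants: 1 methyl 4-methylphenyl sulfoxide (racemic)
Product: 2 1-[(4-methylphenyl)sulfinyl]propan-2-one
Conditions: LiN(iPr)2 (2.1 equiv), THF, −78 °C; EtOAc, −78 → 0 °C; aq. NH4Cl
Reagents that add atoms: ethyl acetate, CCOC(C)=O
Why: Claisen-type acylation of the α-sulfinyl carbanion by the ester; the second equivalent of base deprotonates the more acidic β-keto sulfoxide as it forms, which should prevent double acylation.

**Step 2**
Reactants: 2 1-[(4-methylphenyl)sulfinyl]propan-2-one
Product: 3 4-(dimethylamino)-3-[(4-methylphenyl)sulfinyl]but-3-en-2-one (alkene geometry not controlled)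
Conditions: Me2NCH(OMe)2 (1.2 equiv), PhMe, 60 °C
Reagents that add atoms: N,N-dimethylformamide dimethyl acetal, COC(OC)N(C)C
Why: Enaminone formation by amide-acetal condensation at the methylene activated by both S=O and C=O; the far less acidic methyl group should stay untouched.

**Step 3**
Reactants: 4 3,4-bis(benzyloxy)benzoic acid
Product: 5 3,4-bis(benzyloxy)benzoyl chloride
Conditions: (COCl)2, DMF (cat.), CH2Cl2, 0 °C → rt
Reagents that add atoms: oxalyl chloride, O=C(Cl)C(Cl)=O
Why: Acid chloride formation through the catalytic Vilsmeier-type chloroiminium species; aryl benzyl ethers are inert to it.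

**Step 4**
Reactants: 3 4-(dimethylamino)-3-[(4-methylphenyl)sulfinyl]but-3-en-2-one; 5 3,4-bis(benzyloxy)benzoyl chloride
Product: 7 2-[3,4-bis(benzyloxy)phenyl]-5-[(4-methylphenyl)sulfinyl]-4H-pyran-4-one, via enaminodiketone 6 (not isolated)
Conditions: LiN(SiMe3)2 (2.5 equiv), THF, −78 °C; then 5, −78 → −20 °C; then CF3CO2H, CH2Cl2, rt
Reagents that add atoms: none
Why: C-aroylation of the lithium enolate of the methyl ketone (the only enolisable position) gives 1,3-diketone 6, whose enol oxygen adds to the enaminone carbon under acid and expels dimethylamine to close the pyran-4-one, the established γ-pyrone synthesis from enaminones and acid chlorides.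

**Step 5**
Reactants: 8 methyl 3-oxobutanoate (methyl acetoacetate)
Product: 9 methyl 2-diazo-3-oxobutanoate
Conditions: 4-acetamidobenzenesulfonyl azide, Et3N, MeCN, 0 °C → rt
Reagents that add atoms: 4-acetamidobenzenesulfonyl azide, CC(=O)Nc1ccc(cc1)S(=O)(=O)N=[N+]=[N-]
Why: Regitz diazo transfer to the active methylene of a β-keto ester.

**Step 6**
Reactants: 9 methyl 2-diazo-3-oxobutanoate
Product: 10 methyl 2-(benzyloxy)-3-oxobutanoate (racemic)
Conditions: BnOH (1.5 equiv), Rh2(OAc)4 (1 mol %), CH2Cl2, reflux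
Reagents that add atoms: benzyl alcohol, OCc1ccccc1
Why: Rhodium-carbenoid O–H insertion of the α-diazo-β-keto ester into the alcohol; the new C2 stereocentre forms as a racemate and is removed by enol silylation in the next step.

**Step 7**
Reactants: 10 methyl 2-(benzyloxy)-3-oxobutanoate
Product: 11 methyl 2-(benzyloxy)-3-[(trimethylsilyl)oxy]but-2-enoate (E and Z mixture)
Conditions: Me3SiCl (1.5 equiv), Et3N (1.6 equiv), PhMe, rt; filter, concentrate
Reagents that add atoms: chlorotrimethylsilane, C[Si](C)(C)Cl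
Why: O-silylation of the enol of the β-keto ester, the first stage of the standard two-stage preparation of 1,3-bis(silyloxy)dienes.

**Step 8**
Reactants: 11 methyl 2-(benzyloxy)-3-[(trimethylsilyl)oxy]but-2-enoate
Product: 12 2-(benzyloxy)-1-methoxy-1,3-bis[(trimethylsilyl)oxy]buta-1,3-diene (E and Z mixture, used crude)
Conditions: LiN(iPr)2 (1.2 equiv), THF, −78 °C; Me3SiCl, −78 → 0 °C; pentane, filter
Reagents that add atoms: chlorotrimethylsilane, C[Si](C)(C)Cl
Why: Kinetic γ-deprotonation of the vinylogous ester at its methyl group and O-silylation of the dienolate, as in the preparation of Chan-type dienes.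

**Step 9**
Reactants: 7 2-[3,4-bis(benzyloxy)phenyl]-5-[(4-methylphenyl)sulfinyl]-4H-pyran-4-one; 12 2-(benzyloxy)-1-methoxy-1,3-bis[(trimethylsilyl)oxy]buta-1,3-diene
Product: 15 6-(benzyloxy)-2-[3,4-bis(benzyloxy)phenyl]-5,7-dihydroxy-4H-chromen-4-one, via cis-fused sulfinyl cycloadduct 13 (not isolated), via 5,8-dihydrochromenone mixed ketal 14 (not isolated)
Conditions: 12 (2 equiv), PhMe, 0 → 60 °C; then 1 M HCl, THF, rt
Reagents that add atoms: none
Why: Proposed new method: diene 12 should add in a normal-demand [4+2] (asynchronous, or Mukaiyama–Michael addition followed by closure through the silyloxyallyl cation) across C5=C6 of pyranone 7, its CH2 terminus bonding to C6 (β to both C=O and S=O, the future C8a) and its ketene-acetal carbon to the sulfinyl-bearing C5 (the future C4a), to give cis-fused 13; syn-elimination of 4-methylbenzenesulfenic acid (S and the C8a–H are cis) gives 14, and loss of methanol from the C5 mixed ketal, tautomerisation of the C8 methylene and acid desilylation give arene 15. The closest known reactions are the Diels–Alder/eliminative aromatisations of sulfinyl- and haloquinones and of 3-acceptor-substituted chromones with 1-alkoxy-1,3-bis(silyloxy)dienes; a monocyclic sulfinylpyranone with a 2-alkoxy diene has not been shown. Ring A is closed by an intermolecular suprafacial [4+2] cycloaddition that forms C4a–C5 and C8–C8a of a six-membered carbocycle. The stereocentres of 13 (C4a, C5, C8a, sulfur) are transient and are erased on aromatisation, so none needs control beyond the cis fusion that the cycloaddition itself gives. The step needs site selectivity for C5=C6 over the aryl-bearing C2=C3 and head-to-tail regiochemistry; the sulfinyl group secures both, since it makes C5=C6 the only doubly activated alkene and polarises it toward attack at C6, and the quaternary C4a of 13 blocks opening of the pyran ring by β-elimination of the ring oxygen.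

**Step 10**
Reactants: 15 6-(benzyloxy)-2-[3,4-bis(benzyloxy)phenyl]-5,7-dihydroxy-4H-chromen-4-one
Product: 16 6-(benzyloxy)-2-[3,4-bis(benzyloxy)phenyl]-5-hydroxy-4-oxo-4H-chromen-7-yl hydrogen sulfate
Conditions: SO3·pyridine (3 equiv), pyridine, rt → 40 °C; then Dowex 50W (Na+ form), MeOH–H2O
Reagents that add atoms: sulfur trioxide–pyridine complex, [O-]S(=O)(=O)[n+]1ccccc1
Why: O-sulfonation of a phenol by an SO3–amine complex; the 5-OH is held in a hydrogen bond to the C4 carbonyl, so the more acidic 7-OH should react alone.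

**Step 11**
Reactants: 16 6-(benzyloxy)-2-[3,4-bis(benzyloxy)phenyl]-5-hydroxy-4-oxo-4H-chromen-7-yl hydrogen sulfate
Product: 17 2-(3,4-dihydroxyphenyl)-5,6-dihydroxy-4-oxo-4H-chromen-7-yl hydrogen sulfate (6-hydroxyluteolin 7-sulfate)
Conditions: H2 (1 atm), 10% Pd/C, MeOH–THF, rt, under exclusion of air on work-up; then Dowex 50W (H+ form), 0 °C, lyophilise
Reagents that add atoms: none
Why: Catalytic hydrogenolysis of the three aryl benzyl ethers; aryl sulfate monoester salts and the flavone C2=C3 bond should not be reduced at 1 atm, and the pyridine-free sodium salt avoids amine inhibition of the catalyst.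

**Compound list**

1 | methyl 4-methylphenyl sulfoxide (racemic) | Cc1ccc(cc1)S(C)=O | starting material
2 | 1-[(4-methylphenyl)sulfinyl]propan-2-one (racemic at S) | CC(=O)CS(=O)c1ccc(C)cc1 | intermediate
3 | 4-(dimethylamino)-3-[(4-methylphenyl)sulfinyl]but-3-en-2-one (racemic at S, E/Z not controlled) | CC(=O)C(=CN(C)C)S(=O)c1ccc(C)cc1 | intermediate
4 | 3,4-bis(benzyloxy)benzoic acid | OC(=O)c1ccc(OCc2ccccc2)c(OCc2ccccc2)c1 | starting material
5 | 3,4-bis(benzyloxy)benzoyl chloride | ClC(=O)c1ccc(OCc2ccccc2)c(OCc2ccccc2)c1 | intermediate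
6 | 1-[3,4-bis(benzyloxy)phenyl]-6-(dimethylamino)-5-[(4-methylphenyl)sulfinyl]hex-5-ene-1,3-dione (formed as its lithium enolate, not isolated) | CN(C)C=C(C(=O)CC(=O)c1ccc(OCc2ccccc2)c(OCc2ccccc2)c1)S(=O)c1ccc(C)cc1 | intermediate
7 | 2-[3,4-bis(benzyloxy)phenyl]-5-[(4-methylphenyl)sulfinyl]-4H-pyran-4-one (racemic at S) | Cc1ccc(cc1)S(=O)c1coc(-c2ccc(OCc3ccccc3)c(OCc3ccccc3)c2)cc1=O | intermediate
8 | methyl 3-oxobutanoate | COC(=O)CC(C)=O | starting material
9 | methyl 2-diazo-3-oxobutanoate | COC(=O)C(=[N+]=[N-])C(C)=O | intermediate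
10 | methyl 2-(benzyloxy)-3-oxobutanoate (racemic) | COC(=O)C(OCc1ccccc1)C(C)=O | intermediate
11 | methyl 2-(benzyloxy)-3-[(trimethylsilyl)oxy]but-2-enoate (E/Z mixture) | COC(=O)C(OCc1ccccc1)=C(C)O[Si](C)(C)C | intermediate
12 | 2-(benzyloxy)-1-methoxy-1,3-bis[(trimethylsilyl)oxy]buta-1,3-diene (E/Z mixture) | COC(O[Si](C)(C)C)=C(OCc1ccccc1)C(=C)O[Si](C)(C)C | intermediate
13 | 6-(benzyloxy)-2-[3,4-bis(benzyloxy)phenyl]-5-methoxy-4a-[(4-methylphenyl)sulfinyl]-5,7-bis[(trimethylsilyl)oxy]-4a,5,8,8a-tetrahydro-4H-chromen-4-one (cis-fused, racemic diastereomer mixture, not isolated) | COC1(O[Si](C)(C)C)C(OCc2ccccc2)=C(O[Si](C)(C)C)CC2OC(-c3ccc(OCc4ccccc4)c(OCc4ccccc4)c3)=CC(=O)C12S(=O)c1ccc(C)cc1 | intermediate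
14 | 6-(benzyloxy)-2-[3,4-bis(benzyloxy)phenyl]-5-methoxy-5,7-bis[(trimethylsilyl)oxy]-5,8-dihydro-4H-chromen-4-one (racemic, not isolated) | COC1(O[Si](C)(C)C)C(OCc2ccccc2)=C(O[Si](C)(C)C)CC2=C1C(=O)C=C(O2)-c1ccc(OCc2ccccc2)c(OCc2ccccc2)c1 | intermediate
15 | 6-(benzyloxy)-2-[3,4-bis(benzyloxy)phenyl]-5,7-dihydroxy-4H-chromen-4-one | O=c1cc(-c2ccc(OCc3ccccc3)c(OCc3ccccc3)c2)oc2cc(O)c(OCc3ccccc3)c(O)c12 | intermediate
16 | 6-(benzyloxy)-2-[3,4-bis(benzyloxy)phenyl]-5-hydroxy-4-oxo-4H-chromen-7-yl hydrogen sulfate | O=c1cc(-c2ccc(OCc3ccccc3)c(OCc3ccccc3)c2)oc2cc(OS(=O)(=O)O)c(OCc3ccccc3)c(O)c12 | intermediate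
17 | 2-(3,4-dihydroxyphenyl)-5,6-dihydroxy-4-oxo-4H-chromen-7-yl hydrogen sulfate (6-hydroxyluteolin 7-sulfate) | O=c1cc(-c2ccc(O)c(O)c2)oc2cc(OS(=O)(=O)O)c(O)c(O)c12 | target

**Step count**

Total steps: 11. Longest linear sequence: 7 (steps 5, 6, 7, 8, 9, 10, 11); the pyranone branch contributes 6 (steps 1, 2, 4, 9, 10, 11).

**Steps most likely to fail**

Step 9. The diene may add only once, at C6 of the pyranone, without closing onto the congested sulfinyl-bearing carbon; the pyran ring can then open by β-elimination of the ring oxygen, or the diene may be consumed by protodesilylation or by the sulfenic acid that is released. The fallback uses known chemistry, sets out from acid chloride 5 and comes back to the route at target 17.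
- O-aroylation of commercial 1-(6-hydroxy-2,3,4-trimethoxyphenyl)ethanone with 5 in pyridine should give 2-acetyl-3,4,5-trimethoxyphenyl 3,4-bis(benzyloxy)benzoate F1.
- Baker–Venkataraman rearrangement (KOH, pyridine, 50 °C) should give 1-[3,4-bis(benzyloxy)phenyl]-3-(6-hydroxy-2,3,4-trimethoxyphenyl)propane-1,3-dione F2.
- Cyclodehydration (p-TsOH, PhMe, reflux) should give 2-[3,4-bis(benzyloxy)phenyl]-5,6,7-trimethoxy-4H-chromen-4-one F3.
- BBr3 (CH2Cl2, −78 °C → rt) should cleave all five ethers to 6-hydroxyluteolin F4.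
- Ac2O in pyridine should give 6-hydroxyluteolin pentaacetate F5.
- PhSH and imidazole in NMP at 0 °C should remove only the most activated ester to give the 7-hydroxy tetraacetate F6.
- SO3·pyridine should give the 7-sulfate tetraacetate F7.
- NH3 in MeOH at 0 °C under argon, then H+ ion exchange, should remove the four acetates and give 17.

Step 10. O-sulfonation of the 7-hydroxyl, which is flanked by the 6-benzyloxy group, may be slow or incomplete; forcing it may sulfate the chelated 5-hydroxyl as well, and the charged monoester may be lost or hydrolysed on isolation. The fallback sets out from 15 and comes back at 16. It installs the sulfate as a neutral protected diester: 2,2,2-trichloroethyl chlorosulfate with Et3N and DMAP in THF should give 6-(benzyloxy)-2-[3,4-bis(benzyloxy)phenyl]-5-hydroxy-4-oxo-4H-chromen-7-yl 2,2,2-trichloroethyl sulfate F8, which can be chromatographed on silica. Reductive removal of the trichloroethyl group with Zn and HCO2NH4 in MeOH at rt should then give 16 without touching the benzyl ethers.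

Step 4. The enolate may be aroylated on oxygen, the acid chloride may activate the sulfoxide oxygen and cause Pummerer-type loss of the sulfinyl group, or the vinyl sulfoxide may decompose under the acidic ring closure. The fallback sets out from acid chloride 5 and comes back at pyranone 7. It carries sulfur at the sulfide level and oxidises after the ring is formed.
- S-alkylation of 4-methylbenzenethiol with chloroacetone (K2CO3, acetone) should give 1-[(4-methylphenyl)sulfanyl]propan-2-one F9.
- Me2NCH(OMe)2 should give 4-(dimethylamino)-3-[(4-methylphenyl)sulfanyl]but-3-en-2-one F10.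
- LiN(SiMe3)2 and 5 should give 1-[3,4-bis(benzyloxy)phenyl]-6-(dimethylamino)-5-[(4-methylphenyl)sulfanyl]hex-5-ene-1,3-dione F11, which CF3CO2H should close to 2-[3,4-bis(benzyloxy)phenyl]-5-[(4-methylphenyl)sulfanyl]-4H-pyran-4-one F12.
- One equivalent of mCPBA in CH2Cl2 at −40 °C should oxidise the sulfide to sulfoxide 7.

**Further compounds**

F1 | step 9 | 2-acetyl-3,4,5-trimethoxyphenyl 3,4-bis(benzyloxy)benzoate | CC(=O)c1c(OC(=O)c2ccc(OCc3ccccc3)c(OCc3ccccc3)c2)cc(OC)c(OC)c1OC
F2 | step 9 | 1-[3,4-bis(benzyloxy)phenyl]-3-(6-hydroxy-2,3,4-trimethoxyphenyl)propane-1,3-dione | COc1cc(O)c(C(=O)CC(=O)c2ccc(OCc3ccccc3)c(OCc3ccccc3)c2)c(OC)c1OC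
F3 | step 9 | 2-[3,4-bis(benzyloxy)phenyl]-5,6,7-trimethoxy-4H-chromen-4-one | COc1cc2oc(-c3ccc(OCc4ccccc4)c(OCc4ccccc4)c3)cc(=O)c2c(OC)c1OC
F4 | step 9 | 2-(3,4-dihydroxyphenyl)-5,6,7-trihydroxy-4H-chromen-4-one (6-hydroxyluteolin) | O=c1cc(-c2ccc(O)c(O)c2)oc2cc(O)c(O)c(O)c12
F5 | step 9 | 2-[3,4-bis(acetyloxy)phenyl]-4-oxo-4H-chromene-5,6,7-triyl triacetate | CC(=O)Oc1ccc(cc1OC(C)=O)-c1cc(=O)c2c(OC(C)=O)c(OC(C)=O)c(OC(C)=O)cc2o1
F6 | step 9 | 2-[3,4-bis(acetyloxy)phenyl]-7-hydroxy-4-oxo-4H-chromene-5,6-diyl diacetate | CC(=O)Oc1ccc(cc1OC(C)=O)-c1cc(=O)c2c(OC(C)=O)c(OC(C)=O)c(O)cc2o1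
F7 | step 9 | 2-[3,4-bis(acetyloxy)phenyl]-4-oxo-7-(sulfooxy)-4H-chromene-5,6-diyl diacetate | CC(=O)Oc1ccc(cc1OC(C)=O)-c1cc(=O)c2c(OC(C)=O)c(OC(C)=O)c(OS(=O)(=O)O)cc2o1
F8 | step 10 | 6-(benzyloxy)-2-[3,4-bis(benzyloxy)phenyl]-5-hydroxy-4-oxo-4H-chromen-7-yl 2,2,2-trichloroethyl sulfate | O=c1cc(-c2ccc(OCc3ccccc3)c(OCc3ccccc3)c2)oc2cc(OS(=O)(=O)OCC(Cl)(Cl)Cl)c(OCc3ccccc3)c(O)c12
F9 | step 4 | 1-[(4-methylphenyl)sulfanyl]propan-2-one | CC(=O)CSc1ccc(C)cc1
F10 | step 4 | 4-(dimethylamino)-3-[(4-methylphenyl)sulfanyl]but-3-en-2-one | CC(=O)C(=CN(C)C)Sc1ccc(C)cc1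
F11 | step 4 | 1-[3,4-bis(benzyloxy)phenyl]-6-(dimethylamino)-5-[(4-methylphenyl)sulfanyl]hex-5-ene-1,3-dione | CN(C)C=C(C(=O)CC(=O)c1ccc(OCc2ccccc2)c(OCc2ccccc2)c1)Sc1ccc(C)cc1
F12 | step 4 | 2-[3,4-bis(benzyloxy)phenyl]-5-[(4-methylphenyl)sulfanyl]-4H-pyran-4-one | Cc1ccc(cc1)Sc1coc(-c2ccc(OCc3ccccc3)c(OCc3ccccc3)c2)cc1=O
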